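The dihydrochalcone is cut at Cα–Cβ into the ring A ketone 6-acetyl-5,7-dihydroxy-2,2-dimethylchroman and 2,2-dimethylchroman-6-carbaldehyde. Everything rests on the dihydropyran ring of the second, phenol-free chroman: its O1–C2(CH3)2 unit is acetone, inserted between the homobenzylic carbon C3 and the aromatic carbon C8a. In one pot the Grignard reagent from 1-(2-bromoethyl)-2-fluorobenzene adds to acetone (C2–C3) and the resulting tertiary alkoxide displaces the ortho fluoride (O1–C8a), so the heterocycle is annulated from a simple fluoroarene and acetone. Para formylation, Claisen–Schmidt condensation and hydrogenation complete the route.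

Key step: step 1

Remark: the target has no stereocentre, so no stereocontrol is required; compounds 1, 2, 8 and 9 and all reagents named are taken to be catalogue chemicals.

Step 1
Reactants: 1 1-(2-bromoethyl)-2-fluorobenzene; 2 acetone
Product: 6 2,2-dimethylchroman, via Grignard reagent 3 (not isolated), via bromomagnesium alkoxide 4 (not isolated), via potassium alkoxide 5 (not isolated)
Conditions: Mg, THF, 40 °C; 2 (1.05 equiv), 0 °C to rt; then KOtBu (3 equiv), DMSO, THF distilled off, 100 °C (one pot)
Reagents that add atoms: none
Why: Mg inserts into the primary C–Br bond and the Grignard carbon C3 of 3 adds to the acetone carbonyl (Grignard 1,2-addition), which forms C2–C3 and the tertiary alkoxide 4; KOtBu in DMSO converts 4 into the poorly ion-paired potassium alkoxide 5, whose oxygen attacks the fluorine-bearing carbon C8a ortho to the tether and expels fluoride through a Meisenheimer-type σ-complex (intramolecular SNAr), which forms O1–C8a. The closest known reaction types are the Grignard synthesis of tertiary alcohols and the base-mediated cyclisation of 3-(2-fluorophenyl)propan-1-ols to chromans. The dihydropyran ring closes in a 6-exo-trig addition–elimination at the aromatic carbon. No stereocentre arises because C2 carries two methyl groups. The step needs the tethered alkoxide to win over tert-butoxide at an unactivated ring: the six-membered transition state, the gem-dimethyl (Thorpe–Ingold) effect and fluoride as the best SNAr leaving group should secure this, and an elimination–addition path through the C8–C8a aryne would be steered by the tether to the same ring.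

Step 2
Reactants: 6 2,2-dimethylchroman
Product: 7 2,2-dimethylchroman-6-carbaldehyde
Conditions: Cl2CHOMe, TiCl4, CH2Cl2, −10 to 0 °C; then ice–water
Reagents that add atoms: dichloromethyl methyl ether COC(Cl)Cl; water O
Why: Rieche formylation, in which the TiCl4-activated chloro(methoxy)methyl cation should attack C6, para to the ring oxygen and the least hindered activated position (C8, ortho to O1, is the expected minor site), and the α-chloro ether is hydrolysed to the aldehyde on work-up.

Step 3
Reactants: 8 2,4,6-trihydroxyacetophenone; 9 isoprene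
Product: 10 1-(5,7-dihydroxy-2,2-dimethylchroman-6-yl)ethanone
Conditions: 9 (0.9 equiv, slow addition), Amberlyst 15, THF–heptane, 65 °C
Reagents that add atoms: none
Why: Acid-catalysed Friedel–Crafts prenylation at one of the two equivalent free ring positions followed by Markovnikov cycloetherification of the prenyl group should close the chroman mainly through the 4-OH, because hydrogen bonding to the acetyl group lowers the nucleophilicity of the flanking 2-OH; the 8-acetyl isomer and doubly annulated material, kept low by limiting 9, would be removed by chromatography.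

Step 4
Reactants: 10 1-(5,7-dihydroxy-2,2-dimethylchroman-6-yl)ethanone; 7 2,2-dimethylchroman-6-carbaldehyde
Product: 11 (E)-1-(5,7-dihydroxy-2,2-dimethylchroman-6-yl)-3-(2,2-dimethylchroman-6-yl)prop-2-en-1-one
Conditions: KOH (50% aq.), EtOH, rt, 48 h; then cold dilute HCl to pH 4
Reagents that add atoms: none
Why: Claisen–Schmidt (crossed aldol) condensation, in which the methyl ketone enolate of 10 adds to the non-enolisable aldehyde 7 and E1cB dehydration gives the thermodynamically favoured E-enone, while the strongly basic medium keeps the 2',6'-dihydroxychalcone open as its phenoxide instead of the flavanone.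

Step 5
Reactants: 11 (E)-1-(5,7-dihydroxy-2,2-dimethylchroman-6-yl)-3-(2,2-dimethylchroman-6-yl)prop-2-en-1-one
Product: 12 1-(5,7-dihydroxy-2,2-dimethylchroman-6-yl)-3-(2,2-dimethylchroman-6-yl)propan-1-one (target)
Conditions: H2 (1 atm), Pd/C (10 wt%), EtOAc, rt
Reagents that add atoms: none
Why: Heterogeneous catalytic hydrogenation should reduce the conjugated C=C bond much faster than the hydrogen-bonded aryl ketone or the aryl ether rings, so the dihydrochalcone forms without loss of the carbonyl group and no stereocentre is created.

Compound list
1 | 1-(2-bromoethyl)-2-fluorobenzene | Fc1ccccc1CCBr | starting material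
2 | acetone | CC(C)=O | starting material
3 | [2-(2-fluorophenyl)ethyl]magnesium bromide | Fc1ccccc1CC[Mg]Br | intermediate (not isolated)
4 | bromomagnesium 4-(2-fluorophenyl)-2-methylbutan-2-olate | CC(C)(CCc1ccccc1F)O[Mg]Br | intermediate (not isolated)
5 | potassium 4-(2-fluorophenyl)-2-methylbutan-2-olate | CC(C)(CCc1ccccc1F)[O-].[K+] | intermediate (not isolated)
6 | 2,2-dimethylchroman | CC1(C)CCc2ccccc2O1 | intermediate
7 | 2,2-dimethylchroman-6-carbaldehyde | CC1(C)CCc2cc(C=O)ccc2O1 | intermediate
8 | 2,4,6-trihydroxyacetophenone | CC(=O)c1c(O)cc(O)cc1O | starting material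
9 | isoprene (2-methylbuta-1,3-diene) | C=CC(C)=C | starting material
10 | 1-(5,7-dihydroxy-2,2-dimethylchroman-6-yl)ethanone | CC(=O)c1c(O)cc2c(c1O)CCC(C)(C)O2 | intermediate
11 | (E)-1-(5,7-dihydroxy-2,2-dimethylchroman-6-yl)-3-(2,2-dimethylchroman-6-yl)prop-2-en-1-one | CC1(C)CCc2cc(/C=C/C(=O)c3c(O)cc4c(c3O)CCC(C)(C)O4)ccc2O1 | intermediate
12 | 1-(5,7-dihydroxy-2,2-dimethylchroman-6-yl)-3-(2,2-dimethylchroman-6-yl)propan-1-one | CC1(C)CCc2cc(CCC(=O)c3c(O)cc4c(c3O)CCC(C)(C)O4)ccc2O1 | target

Total step count: 5
Longest linear sequence: 4 steps (steps 1, 2, 4 and 5)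

Steps most likely to fail

Step 1. The alkoxide may fail to displace fluoride from the unactivated ring, so that the reaction stops at the open-chain tertiary alcohol, or tert-butoxide may substitute intermolecularly. The fallback sets out from acetone 2 and returns at 6. Commercial 1-(2-bromoethyl)-2-chlorobenzene is converted with Mg in THF (the aryl chloride is inert) into [2-(2-chlorophenyl)ethyl]magnesium bromide F1. F1 adds to 2 and gives bromomagnesium 4-(2-chlorophenyl)-2-methylbutan-2-olate F2, and aqueous NH4Cl work-up gives 4-(2-chlorophenyl)-2-methylbutan-2-ol F3. A palladium-catalysed intramolecular C–O coupling (Buchwald–Hartwig etherification; Pd(OAc)2, 2-di-tert-butylphosphino-2',4',6'-triisopropylbiphenyl, Cs2CO3, toluene, 90 °C) should then close the ring to 6. This replaces the SNAr ring closure by C–O reductive elimination at palladium and still builds the same two bonds.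

Step 3. Ring closure may go through the ortho oxygen to a comparable extent (poor regioselectivity between the two phenolic oxygens), and a second prenylation may consume the product. The fallback sets out from isoprene 9 and returns at 10. Isoprene 9 is condensed with an excess of symmetric phloroglucinol (Amberlyst 15, THF–heptane, 65 °C), which raises no regiochemical question and should give 2,2-dimethylchroman-5,7-diol F4. NaH and MOMCl in DMF give 5,7-bis(methoxymethoxy)-2,2-dimethylchroman F5. n-BuLi in THF at 0 °C should lithiate C6, the position flanked by both MOM ethers (directed ortho-metalation), to [5,7-bis(methoxymethoxy)-2,2-dimethylchroman-6-yl]lithium F6. Acylation with N-methoxy-N-methylacetamide and NH4Cl work-up give 1-[5,7-bis(methoxymethoxy)-2,2-dimethylchroman-6-yl]ethanone F7. HCl in MeOH at 40 °C removes both MOM groups and gives 10.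

Step 4. The doubly deprotonated ketone may condense only slowly, and the 2',6'-dihydroxychalcone may cyclise to the flavanone during acidification, after which neutral hydrogenation no longer delivers the open chain. The fallback sets out from 10 and returns at 12. BnBr and K2CO3 in DMF at 80 °C give 1-[5,7-bis(benzyloxy)-2,2-dimethylchroman-6-yl]ethanone F8. Claisen–Schmidt condensation of F8 with 7 (KOH, EtOH, rt) gives (E)-1-[5,7-bis(benzyloxy)-2,2-dimethylchroman-6-yl]-3-(2,2-dimethylchroman-6-yl)prop-2-en-1-one F9, which cannot cyclise. H2 and Pd/C in EtOAc–MeOH then reduce the C=C bond and cleave both benzyl ethers in one operation to give 12.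

Further compounds
F1 | step 1 | [2-(2-chlorophenyl)ethyl]magnesium bromide | Clc1ccccc1CC[Mg]Br
F2 | step 1 | bromomagnesium 4-(2-chlorophenyl)-2-methylbutan-2-olate | CC(C)(CCc1ccccc1Cl)O[Mg]Br
F3 | step 1 | 4-(2-chlorophenyl)-2-methylbutan-2-ol | CC(C)(O)CCc1ccccc1Cl
F4 | step 3 | 2,2-dimethylchroman-5,7-diol | CC1(C)CCc2c(O)cc(O)cc2O1
F5 | step 3 | 5,7-bis(methoxymethoxy)-2,2-dimethylchroman | COCOc1cc(OCOC)c2c(c1)OC(C)(C)CC2
F6 | step 3 | [5,7-bis(methoxymethoxy)-2,2-dimethylchroman-6-yl]lithium | [Li]c1c(OCOC)cc2c(c1OCOC)CCC(C)(C)O2
F7 | step 3 | 1-[5,7-bis(methoxymethoxy)-2,2-dimethylchroman-6-yl]ethanone | CC(=O)c1c(OCOC)cc2c(c1OCOC)CCC(C)(C)O2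
F8 | step 4 | 1-[5,7-bis(benzyloxy)-2,2-dimethylchroman-6-yl]ethanone | CC(=O)c1c(OCc3ccccc3)cc2c(c1OCc4ccccc4)CCC(C)(C)O2
F9 | step 4 | (E)-1-[5,7-bis(benzyloxy)-2,2-dimethylchroman-6-yl]-3-(2,2-dimethylchroman-6-yl)prop-2-en-1-one | CC1(C)CCc2cc(/C=C/C(=O)c3c(OCc5ccccc5)cc4c(c3OCc6ccccc6)CCC(C)(C)O4)ccc2O1
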